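## The problem

Kanzonol I (24) is an isoflavan: ring A is fused to the dihydropyran ring C, and C3 of ring C carries ring B through C1′. Ring A is fully differentiated (methoxy groups on C5 and C7, a prenyl group on C6, O1 on C8a). Ring B is part of a 2,2-dimethyl-2H-chromene whose pyran oxygen sits on C2′ and whose free phenol sits on C4′, so each arene has oxygen atoms that must be told apart. The only stereocentre is C3 (R), a tertiary benzylic C–H between two methylene groups. Nothing else in the molecule can control it, so it has to be set by a reagent or catalyst and must never pass through a carbonyl group or a cation afterwards. The prenyl double bond, the chromene double bond (a styrene flanked by two ring oxygens) and both electron-rich rings exclude hydrogenation, strong Lewis acids, hard oxidants and late electrophilic halogenation. The enabling feature is that C3 and C4 form a two-carbon unit with one arene at each end: C3 bears C1′ of ring B, C4 is bonded to C4a of ring A, and the third substituent of C3 is the single methylene carbon C2. A vinyl group on boron can therefore take up both arenes in one operation, with boron left on C3 as the placeholder for C2 and the C8a oxygen ready to close ring C afterwards.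

## Retrosynthesis

**O–Si, O1–C2 and the acetal.** Kanzonol I (24) is traced to its C4′ silyl ether 23, and ring C is opened at O1–C2 to give phenol–alcohol 22. Cutting O1–C2 rather than the aryl C–O bond O1–C8a keeps the natural oxygen on ring A. The forward step is then only a Mitsunobu displacement at a primary, non-stereogenic carbon, which cannot disturb C3. Cutting C4–C4a instead would need a Friedel–Crafts closure beside the acid-sensitive chromene. The ring B phenol stays silylated so that only one phenoxide is present during closure. Phenol 22 comes from its methoxymethyl ether 21 by mild acid.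

**C2–C3.** In 21 the C2–C3 bond is cut by treating C2 as a methylene carbenoid inserted into a C3–B bond: 21 from primary boronic ester 20, and 20 from secondary boronic ester 18. The neighbouring cut at C3–C4 (auxiliary-controlled enolate benzylation) would need stoichiometric chirality and a carbonyl group next to C3. The chosen cut keeps C3 at the alkane oxidation level and leaves in 18 a carbon bearing boron, ring B and the ring A benzyl group, which is the pattern a conjunctive coupling delivers. The forward reaction must be stereoretentive at a hindered benzylic boron; Matteson homologation followed by oxidation meets this.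

**C3–C1′ and C4–C4a (key disconnection).** Boronic ester 18 is cut at both bonds at once, which strips the two arenes from a vinyl group on boron.
- Ring B arrives as the nucleophile: aryllithium 16, made from bromide 5, adds to vinylboronic ester 15 to give ate complex 17.
- Ring A arrives as the electrophile, bromide 14.
- The roles cannot be exchanged, because the migrating group ends on the boron-bearing carbon.
- A stepwise alternative (olefination, then asymmetric hydroboration) would have no regiocontrol between two benzylic carbons. The single step forms two skeletal bonds and the stereocentre from two aryl bromides of similar size.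
- The forward reaction must cope with an electron-rich, doubly ortho-substituted aryl bromide and with bromide ions from both partners. The ring A oxygen is therefore carried as the small methoxymethyl ether rather than a silyl ether, 17 is used in excess over 14, and potassium triflate is added to take up halide.
- The catalyst is Pd(OAc)2 with a MandyPhos ligand, 1,1′-bis[bis(3,5-dimethylphenyl)phosphino]-2,2′-bis[α-(dimethylamino)benzyl]ferrocene.

**Ring A bromide 14.** The C–Br bond is cut to aryllithium 13, formed by ortho-lithiation of methoxymethyl ether 12. The two ring hydrogens of 12 are equivalent, so only one bromide can form, and no electrophilic bromine meets the prenyl alkene. Ether 12 comes from phenol 11, and 11 from silyl ether 10. The prenyl C–C bond of 10 is cut to aryllithium 9 and prenyl bromide (8); 9 comes from silyl ether 7 of 3,5-dimethoxyphenol (6). Direct C-prenylation of 6 was set aside because phenoxide alkylation favours the ortho position and acid-mediated prenylation gives mixtures. Lithiation of 7 can only occur between the two methoxy groups. The silyl-to-methoxymethyl exchange costs two steps but supplies both the directing group for bromination and the small ortho substituent the key step needs.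

**Ring B bromide 5.** The chromene is cut at its C4–C4a and O1–C2 bonds (C3′ and O–C2′ of the target) to aryl propargyl ether 4. Ether 4 is cut at O–C to phenol 2 and 3-chloro-3-methylbut-1-yne (3), and 2 at O–Si to 4-bromoresorcinol (1). In 1 the bromine already marks C1′, next to the oxygen that becomes the pyran oxygen, and it blocks the second ortho position, so the annulation can only go to C3′. The forward steps ask for silylation of the hydroxyl remote from bromine.

## Roads not taken

**Alternative 1:** Ring B itself is taken apart (C1′–C2′, C2′–C3′, C4′–C5′, C5′–C6′), back to a chroman that already holds the C3 stereocentre and carries an enone diazoketone side chain (A1), plus prenyl siloxyalkyne A2.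
- Forward key step: irradiation of A1 causes Wolff rearrangement; (2+2) addition of A2, four-electron ring opening and six-electron closure then give isoflavan A3, with 2′-hydroxy, 3′-prenyl and 4′-silyloxy groups on the new ring.
- Merits: the substitution pattern of ring B is dictated by the mechanism, no hindered cross-coupling is needed, and C3 is a spectator.
- Weak points: the step creates no stereocentre. The stereocentre of A1 must be made earlier, at a stage where C3 is alpha to a carbonyl group and later gamma to the enone, both of which invite epimerisation under the basic diazo-transfer conditions. The sequence is linear on ring A. After the annulation the chromene must still be closed by dehydrogenative cyclisation of the ortho-prenylphenol in A3, in the presence of the second prenyl group and an electron-rich ring A.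
- Comparison: this road is better in that ring B regiochemistry does not depend on selective silylation of 1 and in that its key step has no steric problem. The chosen plan sets against this its convergence from two commercial phenols, the creation of C3 under catalyst control in the key step, and the absence of a late oxidation.

**Alternative 2:** Ring C is cut at C3–C4 and O1–C2, giving O-Boc salicylaldehyde A4 (ring A) and the E enol ether A6 of ring B with trans-2-phenylcyclohexanol.
- Forward key step: NaBH4 adds to the aldehyde of A4, carbonate transfer and elimination release ortho-quinone methide A5, and A6 adds across it in an inverse-demand (4+2) sense under auxiliary control to give acetal A7.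
- Merits: ring C and the C3 stereocentre form in one low-temperature, metal-free step, and only reductive removal of the acetal oxygen and desilylation remain.
- Weak points: the chirality is stoichiometric, and A6 must be made as a single E isomer. The C2 acetal must be removed by ionic reduction (Et3SiH, BF3·OEt2), conditions under which the chromene double bond, which gives a doubly oxygen-stabilised benzylic cation, and the prenyl group are themselves at risk.
- Comparison: this road closes a ring in its key step and has the shorter endgame (two steps against four), which the chosen plan cannot match. The chosen plan sets against it catalytic enantiocontrol, no surplus heteroatom to remove at C2, and dilute protic acid as its only acidic operation.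

**Alternative 3:** Ring C is cut at O1–C8a after adding a second hydroxymethyl group to C3, giving the prochiral diol A8 with bromine on C8a.
- Forward key step: CuI and a chiral diamine couple one of the two enantiotopic hydroxymethyl oxygens to the aryl bromide, closing ring C and setting C3 as a quaternary centre in A9.
- Merits: catalytic stereocontrol, an achiral and robust substrate, ring closure in the key step, and a centre that cannot epimerise.
- Weak points: the extra carbon of A9 must be excised by oxidation and decarbonylation with a rhodium complex such as RhCl(PPh3)3 at a fully substituted, aryl-bearing carbon. This is a demanding, high-temperature step with β-hydrogens and two isomerisable alkenes nearby. Building the quaternary carbon of A8 with a hindered ring B also lengthens the approach.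
- Comparison: this road equals the chosen plan in catalytic control and is better in closing ring C during the key step. The chosen plan sets against it the direct delivery of the tertiary C–H centre at the correct oxidation level, with no sacrificial carbon.

Key step: step 9

Assumption: the sense of induction of the MandyPhos ligand is taken from simple aryl–aryl conjunctive couplings; the ligand enantiomer that gives the R boronic ester 18 is used, and its antipode is equally available if a model reaction shows the opposite sense.

## Route

Step 1
Reactants: 1 4-bromoresorcinol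
Product: 2 2-bromo-5-(triisopropylsilyloxy)phenol
Conditions: TIPSCl (1.05 equiv), imidazole, CH2Cl2, 0 °C
Reagents that add atoms: chlorotriisopropylsilane, CC(C)[Si](Cl)(C(C)C)C(C)C
Why: Regioselective O-silylation with a bulky silyl chloride should go to the unhindered hydroxyl para to bromine, since the hydroxyl ortho to bromine is shielded and less nucleophilic; any regioisomer or bis-silyl ether should be separable by chromatography, and an NOE measurement on 2 would show which hydroxyl carries silicon.

Step 2
Reactants: 2 2-bromo-5-(triisopropylsilyloxy)phenol; 3 3-chloro-3-methylbut-1-yne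
Product: 4 [4-bromo-3-(2-methylbut-3-yn-2-yloxy)phenoxy]triisopropylsilane
Conditions: DBU, CuCl2·2H2O (cat.), MeCN, 0 °C → rt
Reagents that add atoms: none
Why: Copper-catalysed O-propargylation of a phenol with a tertiary propargylic chloride (copper allenylidene pathway) forms hindered aryl 1,1-dimethylpropargyl ethers where uncatalysed alkylation would mainly eliminate; the aryl bromide and the silyl ether are inert.

Step 3
Reactants: 4 [4-bromo-3-(2-methylbut-3-yn-2-yloxy)phenoxy]triisopropylsilane
Product: 5 8-bromo-2,2-dimethyl-5-(triisopropylsilyloxy)-2H-chromene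
Conditions: o-xylene, 145 °C
Reagents that add atoms: none
Why: Aromatic propargyl Claisen rearrangement to the only free ortho carbon, then 1,5-hydrogen shift and oxa-6π electrocyclisation, gives the 2,2-dimethyl-2H-chromene; bromine blocks the other ortho carbon, so only the 8-bromo-5-silyloxy isomer can arise.

Step 4
Reactants: 6 3,5-dimethoxyphenol
Product: 7 (3,5-dimethoxyphenoxy)triisopropylsilane
Conditions: TIPSCl, imidazole, DMF, rt
Reagents that add atoms: chlorotriisopropylsilane, CC(C)[Si](Cl)(C(C)C)C(C)C
Why: Routine phenol silylation; the triisopropylsilyl ether is chosen because it neither directs lithiation nor leaves room for it at its own ortho positions.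

Step 5
Reactants: 7 (3,5-dimethoxyphenoxy)triisopropylsilane; 8 prenyl bromide (1-bromo-3-methylbut-2-ene)
Product: 10 [3,5-dimethoxy-4-(3-methylbut-2-en-1-yl)phenoxy]triisopropylsilane, via aryllithium 9 (not isolated)
Conditions: n-BuLi, THF, 0 °C → rt; then 8, −78 °C → rt
Reagents that add atoms: none
Why: Directed ortho-metalation removes the hydrogen between the two methoxy groups, the most acidic and doubly coordinated site, while the bulky silyl ether shields the other ring positions and, being para to lithium, cannot migrate; SN2 alkylation of 9 at the primary allylic bromide gives the linear prenyl group.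

Step 6
Reactants: 10 [3,5-dimethoxy-4-(3-methylbut-2-en-1-yl)phenoxy]triisopropylsilane
Product: 11 3,5-dimethoxy-4-(3-methylbut-2-en-1-yl)phenol
Conditions: TBAF, AcOH, THF, 0 °C → rt
Reagents that add atoms: none
Why: Fluoride cleavage of an aryl silyl ether, driven by the Si–F bond and buffered by acetic acid; the prenyl group is untouched.

Step 7
Reactants: 11 3,5-dimethoxy-4-(3-methylbut-2-en-1-yl)phenol
Product: 12 1,3-dimethoxy-5-(methoxymethoxy)-2-(3-methylbut-2-en-1-yl)benzene
Conditions: MOMCl, i-Pr2NEt, CH2Cl2, 0 °C → rt
Reagents that add atoms: chloromethyl methyl ether, COCCl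
Why: O-alkylation of the phenol with MOMCl and a hindered amine base; the methoxymethyl ether is small, stable to organolithiums and the directing group for the next step.

Step 8
Reactants: 12 1,3-dimethoxy-5-(methoxymethoxy)-2-(3-methylbut-2-en-1-yl)benzene
Product: 14 2-bromo-3,5-dimethoxy-1-(methoxymethoxy)-4-(3-methylbut-2-en-1-yl)benzene, via aryllithium 13 (not isolated)
Conditions: n-BuLi, THF, 0 °C; then BrCCl2CCl2Br, −78 °C → rt
Reagents that add atoms: 1,2-dibromo-1,1,2,2-tetrachloroethane, BrC(Cl)(Cl)C(Cl)(Cl)Br
Why: Directed ortho-metalation by the methoxymethoxy group at the ring hydrogen it shares with a methoxy group (both ring hydrogens are equivalent, so one product), then bromine transfer to 13; coordination-directed ring lithiation should outpace removal of the benzylic–allylic protons, and no electrophilic bromine meets the prenyl alkene.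

Step 9
Reactants: 5 8-bromo-2,2-dimethyl-5-(triisopropylsilyloxy)-2H-chromene; 15 vinylboronic acid pinacol ester; 14 2-bromo-3,5-dimethoxy-1-(methoxymethoxy)-4-(3-methylbut-2-en-1-yl)benzene
Product: 18 2-{(1R)-1-[2,2-dimethyl-5-(triisopropylsilyloxy)-2H-chromen-8-yl]-2-[2,4-dimethoxy-6-(methoxymethoxy)-3-(3-methylbut-2-en-1-yl)phenyl]ethyl}-4,4,5,5-tetramethyl-1,3,2-dioxaborolane, via aryllithium 16 (not isolated), via vinylboronate complex 17 (not isolated)
Conditions: 5, t-BuLi (2 equiv), Et2O, −78 °C; 15, −78 °C → rt; solvent switch to THF; 14 (limiting), Pd(OAc)2 (5 mol %), 1,1′-bis[bis(3,5-dimethylphenyl)phosphino]-2,2′-bis[α-(dimethylamino)benzyl]ferrocene (MandyPhos, 6 mol %), CF3SO3K (2 equiv), 60 °C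
Reagents that add atoms: none
Why: Bromine–lithium exchange gives aryllithium 16, which adds to the vacant orbital on boron of 15 to give the tetracoordinate boronate 17. Oxidative addition of 14 to zerovalent palladium bearing the bisphosphine gives an arylpalladium bromide, and the triflate salt removes bromide so that the cationic divalent palladium can bind the vinyl group of 17. Binding triggers a 1,2-metallate shift in which ring B migrates from boron to the alpha carbon anti to palladium (C3–C1′) while the beta carbon bonds to palladium, and reductive elimination then forms C4–C4a and returns zerovalent palladium. The closest known reaction type is the enantioselective palladium-catalysed conjunctive cross-coupling of aryl(vinyl)boronates with aryl triflates and bromides, of which this is a direct application to more substituted partners. No ring is closed. C3 is the only new stereocentre and is set by the catalyst, since the chiral bisphosphine on palladium selects the face of the boronate alkene and anti migration then fixes C3 as R. The metallate shift must beat direct Suzuki-type transfer of vinyl or aryl from boron to palladium, which the wide-bite-angle ligand and the removal of free bromide favour, and palladium must ignore the chromene and prenyl alkenes, which are neutral and far less nucleophilic than the anionic boronate alkene. The small methoxymethyl and methoxy groups are the only ortho substituents on 14, which keeps oxidative addition and alkene binding feasible, and boron stays on C3 for the next step.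

Step 10
Reactants: 18 the R secondary boronic ester of step 9
Product: 21 (2R)-2-[2,2-dimethyl-5-(triisopropylsilyloxy)-2H-chromen-8-yl]-3-[2,4-dimethoxy-6-(methoxymethoxy)-3-(3-methylbut-2-en-1-yl)phenyl]propan-1-ol, via chloromethylboronate complex 19 (not isolated), via homologated boronic ester 20 (not isolated)
Conditions: BrCH2Cl, n-BuLi, THF, −78 °C → rt; then NaBO3·4H2O, THF/H2O, rt
Reagents that add atoms: bromochloromethane, ClCBr; sodium perborate tetrahydrate, [Na+].[O-]OB=O.O.O.O.O
Why: Matteson homologation, in which chloromethyllithium made in situ adds to boron (19) and on warming the secondary benzylic carbon migrates to the methylene carbon with retention, expelling chloride (20); perborate then oxidises the primary C–B bond under conditions mild enough for the aryl silyl ether, and C3 is untouched and stays R.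

Step 11
Reactants: 21 the methoxymethyl-protected primary alcohol of step 10
Product: 22 2-{(2R)-2-[2,2-dimethyl-5-(triisopropylsilyloxy)-2H-chromen-8-yl]-3-hydroxypropyl}-3,5-dimethoxy-4-(3-methylbut-2-en-1-yl)phenol
Conditions: HCl (2 M aq), MeOH, 40 °C
Reagents that add atoms: none
Why: Acid-catalysed acetal exchange removes the phenolic methoxymethyl ether; dilute acid at 40 °C spares the aryl triisopropylsilyl ether, the prenyl group has no free ortho hydroxyl to cyclise onto it, and 2,2-dimethylchromenes of this type are expected to tolerate such conditions.

Step 12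
Reactants: 22 the phenol–alcohol of step 11
Product: 23 (3R)-3-[2,2-dimethyl-5-(triisopropylsilyloxy)-2H-chromen-8-yl]-5,7-dimethoxy-6-(3-methylbut-2-en-1-yl)chromane
Conditions: PPh3, DIAD, THF (0.02 M), 0 °C → rt
Reagents that add atoms: none
Why: Intramolecular Mitsunobu etherification, in which the primary alcohol is activated as its oxyphosphonium ion and displaced by the ring A phenoxide in a 6-exo-tet closure of ring C (O1–C2); C2 is not stereogenic and C3 is a spectator, so the R configuration is carried through.

Step 13
Reactants: 23 O-triisopropylsilyl kanzonol I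
Product: 24 kanzonol I, 8-[(3R)-5,7-dimethoxy-6-(3-methylbut-2-en-1-yl)chroman-3-yl]-2,2-dimethyl-2H-chromen-5-ol
Conditions: TBAF, AcOH, THF, 0 °C
Reagents that add atoms: none
Why: Buffered fluoride cleaves the aryl silyl ether and releases the C4′ phenol; no other group responds.

## Compound list

1 | 4-bromoresorcinol (4-bromobenzene-1,3-diol) | Oc1ccc(Br)c(O)c1 | starting material
2 | 2-bromo-5-(triisopropylsilyloxy)phenol | Oc1cc(O[Si](C(C)C)(C(C)C)C(C)C)ccc1Br | intermediate
3 | 3-chloro-3-methylbut-1-yne | CC(C)(Cl)C#C | starting material
4 | [4-bromo-3-(2-methylbut-3-yn-2-yloxy)phenoxy]triisopropylsilane | C#CC(C)(C)Oc1cc(O[Si](C(C)C)(C(C)C)C(C)C)ccc1Br | intermediate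
5 | 8-bromo-2,2-dimethyl-5-(triisopropylsilyloxy)-2H-chromene | Brc1ccc(O[Si](C(C)C)(C(C)C)C(C)C)c2c1OC(C)(C)C=C2 | intermediate
6 | 3,5-dimethoxyphenol | COc1cc(O)cc(OC)c1 | starting material
7 | (3,5-dimethoxyphenoxy)triisopropylsilane | COc1cc(O[Si](C(C)C)(C(C)C)C(C)C)cc(OC)c1 | intermediate
8 | prenyl bromide (1-bromo-3-methylbut-2-ene) | CC(C)=CCBr | starting material
9 | [2,6-dimethoxy-4-(triisopropylsilyloxy)phenyl]lithium (not isolated) | [Li]c1c(OC)cc(O[Si](C(C)C)(C(C)C)C(C)C)cc1OC | intermediate
10 | [3,5-dimethoxy-4-(3-methylbut-2-en-1-yl)phenoxy]triisopropylsilane | COc1cc(O[Si](C(C)C)(C(C)C)C(C)C)cc(OC)c1CC=C(C)C | intermediate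
11 | 3,5-dimethoxy-4-(3-methylbut-2-en-1-yl)phenol | COc1cc(O)cc(OC)c1CC=C(C)C | intermediate
12 | 1,3-dimethoxy-5-(methoxymethoxy)-2-(3-methylbut-2-en-1-yl)benzene | COCOc1cc(OC)c(CC=C(C)C)c(OC)c1 | intermediate
13 | [2,4-dimethoxy-6-(methoxymethoxy)-3-(3-methylbut-2-en-1-yl)phenyl]lithium (not isolated) | [Li]c1c(OCOC)cc(OC)c(CC=C(C)C)c1OC | intermediate
14 | 2-bromo-3,5-dimethoxy-1-(methoxymethoxy)-4-(3-methylbut-2-en-1-yl)benzene | COCOc1cc(OC)c(CC=C(C)C)c(OC)c1Br | intermediate
15 | vinylboronic acid pinacol ester (4,4,5,5-tetramethyl-2-vinyl-1,3,2-dioxaborolane) | C=CB1OC(C)(C)C(C)(C)O1 | starting material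
16 | [2,2-dimethyl-5-(triisopropylsilyloxy)-2H-chromen-8-yl]lithium (not isolated) | [Li]c1ccc(O[Si](C(C)C)(C(C)C)C(C)C)c2c1OC(C)(C)C=C2 | intermediate
17 | lithium [2,2-dimethyl-5-(triisopropylsilyloxy)-2H-chromen-8-yl](pinacolato)(vinyl)borate (not isolated) | [Li+].C=C[B-]1(c2ccc(O[Si](C(C)C)(C(C)C)C(C)C)c3c2OC(C)(C)C=C3)OC(C)(C)C(C)(C)O1 | intermediate
18 | 2-{(1R)-1-[2,2-dimethyl-5-(triisopropylsilyloxy)-2H-chromen-8-yl]-2-[2,4-dimethoxy-6-(methoxymethoxy)-3-(3-methylbut-2-en-1-yl)phenyl]ethyl}-4,4,5,5-tetramethyl-1,3,2-dioxaborolane | COCOc1cc(OC)c(CC=C(C)C)c(OC)c1C[C@H](c1ccc(O[Si](C(C)C)(C(C)C)C(C)C)c2c1OC(C)(C)C=C2)B1OC(C)(C)C(C)(C)O1 | intermediate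
19 | lithium (chloromethyl)(pinacolato)borate complex of 18, R at C3 (not isolated) | [Li+].COCOc1cc(OC)c(CC=C(C)C)c(OC)c1C[C@H](c1ccc(O[Si](C(C)C)(C(C)C)C(C)C)c2c1OC(C)(C)C=C2)[B-]1(CCl)OC(C)(C)C(C)(C)O1 | intermediate
20 | 2-{(2R)-2-[2,2-dimethyl-5-(triisopropylsilyloxy)-2H-chromen-8-yl]-3-[2,4-dimethoxy-6-(methoxymethoxy)-3-(3-methylbut-2-en-1-yl)phenyl]propyl}-4,4,5,5-tetramethyl-1,3,2-dioxaborolane (not isolated) | COCOc1cc(OC)c(CC=C(C)C)c(OC)c1C[C@H](c1ccc(O[Si](C(C)C)(C(C)C)C(C)C)c2c1OC(C)(C)C=C2)CB1OC(C)(C)C(C)(C)O1 | intermediate
21 | (2R)-2-[2,2-dimethyl-5-(triisopropylsilyloxy)-2H-chromen-8-yl]-3-[2,4-dimethoxy-6-(methoxymethoxy)-3-(3-methylbut-2-en-1-yl)phenyl]propan-1-ol | COCOc1cc(OC)c(CC=C(C)C)c(OC)c1C[C@H](c1ccc(O[Si](C(C)C)(C(C)C)C(C)C)c2c1OC(C)(C)C=C2)CO | intermediate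
22 | 2-{(2R)-2-[2,2-dimethyl-5-(triisopropylsilyloxy)-2H-chromen-8-yl]-3-hydroxypropyl}-3,5-dimethoxy-4-(3-methylbut-2-en-1-yl)phenol | COc1cc(O)c(C[C@H](c2ccc(O[Si](C(C)C)(C(C)C)C(C)C)c3c2OC(C)(C)C=C3)CO)c(OC)c1CC=C(C)C | intermediate
23 | (3R)-3-[2,2-dimethyl-5-(triisopropylsilyloxy)-2H-chromen-8-yl]-5,7-dimethoxy-6-(3-methylbut-2-en-1-yl)chromane | COc1cc2c(c(OC)c1CC=C(C)C)C[C@H](c1ccc(O[Si](C(C)C)(C(C)C)C(C)C)c3c1OC(C)(C)C=C3)CO2 | intermediate
24 | kanzonol I, 8-[(3R)-5,7-dimethoxy-6-(3-methylbut-2-en-1-yl)chroman-3-yl]-2,2-dimethyl-2H-chromen-5-ol | COc1cc2c(c(OC)c1CC=C(C)C)C[C@H](c1ccc(O)c3c1OC(C)(C)C=C3)CO2 | target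

## Step count and least certain steps

Total: 13 steps. Longest linear sequence: 10 steps (steps 4 to 13, from 3,5-dimethoxyphenol); the ring B branch (steps 1 to 3) joins at step 9.

**Step 9 (key step).** The most likely failure is slow oxidative addition of the electron-rich, doubly ortho-substituted bromide 14, together with bromide inhibition. Boronate 17 would then be consumed by protodeboronation or direct Suzuki-type transfer before the metallate shift occurs; a hindered migrating group may also erode facial selection. The fallback leaves the route at 12 and 5 and rejoins at 18, making the C3–C1′ bond by reagent-controlled lithiation–borylation instead.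
- Aryllithium 13, generated from 12 as in step 8, is trapped with ethylene oxide and BF3·OEt2 to give 2-[2,4-dimethoxy-6-(methoxymethoxy)-3-(3-methylbut-2-en-1-yl)phenyl]ethan-1-ol F1.
- F1 is converted with N,N-diisopropylcarbamoyl chloride into the corresponding 2-arylethyl N,N-diisopropylcarbamate F2.
- Aryllithium 16 from 5 is quenched with 2-isopropoxy-4,4,5,5-tetramethyl-1,3,2-dioxaborolane to give the ring B pinacol boronic ester F3.
- Deprotonation of F2 with s-BuLi and (−)-sparteine in Et2O at −78 °C should give the configurationally stable S lithiated carbamate F4, which adds to F3 with retention to form the lithium boronate complex F5.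
- On warming (with MgBr2·OEt2 if needed) ring B migrates from boron to carbon anti to the departing carbamate, with inversion, which should give 18 in the R configuration.

**Step 10.** The most likely failure is collapse of the thermally fragile chloromethyllithium before the hindered secondary benzylic boron captures it. Unchanged 18 would then be oxidised to the secondary alcohol. The fallback leaves at 18 and rejoins at 20, bringing C2 in two stages. The more persistent dichloromethyllithium (from CH2Cl2 and n-BuLi at −100 °C) is added, and ZnCl2-promoted rearrangement gives the α-chloro boronic ester 2-{(2R)-1-chloro-2-[2,2-dimethyl-5-(triisopropylsilyloxy)-2H-chromen-8-yl]-3-[2,4-dimethoxy-6-(methoxymethoxy)-3-(3-methylbut-2-en-1-yl)phenyl]propyl}-4,4,5,5-tetramethyl-1,3,2-dioxaborolane F6, as a mixture of epimers at the chlorinated carbon. LiBHEt3 then delivers hydride to boron, and a second 1,2-shift expels chloride, erases the extra stereocentre and gives 20, which is oxidised to 21 as in step 10.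

**Step 8.** The most likely failure is competing deprotonation at the benzylic–allylic methylene of the prenyl group, or incomplete ring metalation, giving mixtures after the bromine quench. The fallback leaves at 11 and rejoins at 14 using electrophilic substitution. The free phenol 11, whose ring is far more nucleophilic than the alkene, is brominated with NBS in CH2Cl2 at −78 °C to give 2-bromo-3,5-dimethoxy-4-(3-methylbut-2-en-1-yl)phenol F7. MOMCl and i-Pr2NEt then give 14.

**Step 3.** The most likely failure is a sluggish sigmatropic shift, because the only productive ortho carbon lies beside the bulky silyl ether. Prolonged heating could then cause silyl loss or attack at the brominated carbon. The fallback leaves at 2 and rejoins at 5, bypassing the propargyl ether. Phenol 2 is condensed with 3-methylbut-2-enal in the presence of phenylboronic acid and acetic acid in refluxing toluene. The boron template delivers the aldehyde carbon to the single free ortho position, and elimination and oxa-6π closure give 5. No new compound arises on this path (F0).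

## Further compounds

F1 | step 9 | 2-[2,4-dimethoxy-6-(methoxymethoxy)-3-(3-methylbut-2-en-1-yl)phenyl]ethan-1-ol | OCCc1c(OCOC)cc(OC)c(CC=C(C)C)c1OC
F2 | step 9 | 2-[2,4-dimethoxy-6-(methoxymethoxy)-3-(3-methylbut-2-en-1-yl)phenyl]ethyl N,N-diisopropylcarbamate | CC(C)N(C(C)C)C(=O)OCCc1c(OCOC)cc(OC)c(CC=C(C)C)c1OC
F3 | step 9 | 2-[2,2-dimethyl-5-(triisopropylsilyloxy)-2H-chromen-8-yl]-4,4,5,5-tetramethyl-1,3,2-dioxaborolane | CC1(C)OB(c2ccc(O[Si](C(C)C)(C(C)C)C(C)C)c3c2OC(C)(C)C=C3)OC1(C)C
F4 | step 9 | (S)-1-lithio derivative of carbamate F2 (sparteine ligand omitted) | [Li][C@H](OC(=O)N(C(C)C)C(C)C)Cc1c(OCOC)cc(OC)c(CC=C(C)C)c1OC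
F5 | step 9 | lithium boronate complex formed from F4 and F3 | [Li+].COCOc1cc(OC)c(CC=C(C)C)c(OC)c1C[C@@H](OC(=O)N(C(C)C)C(C)C)[B-]1(c2ccc(O[Si](C(C)C)(C(C)C)C(C)C)c3c2OC(C)(C)C=C3)OC(C)(C)C(C)(C)O1
F6 | step 10 | 2-{(2R)-1-chloro-2-[2,2-dimethyl-5-(triisopropylsilyloxy)-2H-chromen-8-yl]-3-[2,4-dimethoxy-6-(methoxymethoxy)-3-(3-methylbut-2-en-1-yl)phenyl]propyl}-4,4,5,5-tetramethyl-1,3,2-dioxaborolane (epimers at C1) | COCOc1cc(OC)c(CC=C(C)C)c(OC)c1C[C@H](c1ccc(O[Si](C(C)C)(C(C)C)C(C)C)c2c1OC(C)(C)C=C2)C(Cl)B1OC(C)(C)C(C)(C)O1
F7 | step 8 | 2-bromo-3,5-dimethoxy-4-(3-methylbut-2-en-1-yl)phenol | COc1cc(O)c(Br)c(OC)c1CC=C(C)C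
F0 | step 3 | none | none
A1 | alternative 1 | (E)-1-diazo-4-[(3R)-5,7-dimethoxy-6-(3-methylbut-2-en-1-yl)chroman-3-yl]but-3-en-2-one | COc1cc2c(c(OC)c1CC=C(C)C)C[C@H](/C=C/C(=O)C=[N+]=[N-])CO2
A2 | alternative 1 | triisopropyl[(5-methylhex-4-en-1-yn-1-yl)oxy]silane | CC(C)=CCC#CO[Si](C(C)C)(C(C)C)C(C)C
A3 | alternative 1 | isoflavan with 2′-hydroxy, 3′-prenyl and 4′-triisopropylsilyloxy ring B | COc1cc2c(c(OC)c1CC=C(C)C)C[C@H](c4ccc(O[Si](C(C)C)(C(C)C)C(C)C)c(CC=C(C)C)c4O)CO2
A4 | alternative 2 | tert-butyl 2-formyl-3,5-dimethoxy-4-(3-methylbut-2-en-1-yl)phenyl carbonate | O=Cc1c(OC(=O)OC(C)(C)C)cc(OC)c(CC=C(C)C)c1OC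
A5 | alternative 2 | 3,5-dimethoxy-6-methylidene-4-(3-methylbut-2-en-1-yl)cyclohexa-2,4-dien-1-one (ring A ortho-quinone methide) | C=C1C(=O)C=C(OC)C(CC=C(C)C)=C1OC
A6 | alternative 2 | (E)-enol ether of ring B, 2,2-dimethyl-8-[2-(trans-2-phenylcyclohexyloxy)ethenyl]-5-(triisopropylsilyloxy)-2H-chromene | CC1(C)C=Cc2c(O[Si](C(C)C)(C(C)C)C(C)C)ccc(/C=C/O[C@@H]3CCCC[C@H]3c3ccccc3)c2O1
A7 | alternative 2 | trans-2-(2-phenylcyclohexyloxy)isoflavan acetal, ring B silyl ether | COc1cc2c(c(OC)c1CC=C(C)C)C[C@H](c4ccc(O[Si](C(C)C)(C(C)C)C(C)C)c5c4OC(C)(C)C=C5)[C@@H](O[C@@H]3CCCC[C@H]3c3ccccc3)O2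
A8 | alternative 3 | 2-{[2-bromo-4,6-dimethoxy-5-(3-methylbut-2-en-1-yl)phenyl]methyl}-2-[2,2-dimethyl-5-(triisopropylsilyloxy)-2H-chromen-8-yl]propane-1,3-diol | COc1cc(Br)c(CC(CO)(CO)c2ccc(O[Si](C(C)C)(C(C)C)C(C)C)c3c2OC(C)(C)C=C3)c(OC)c1CC=C(C)C
A9 | alternative 3 | 3-(hydroxymethyl)isoflavan, ring B silyl ether | COc1cc2c(c(OC)c1CC=C(C)C)C[C@](CO)(c4ccc(O[Si](C(C)C)(C(C)C)C(C)C)c5c4OC(C)(C)C=C5)CO2
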